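**Retrosynthetic overview**
1. Confluentic acid comes from its bis-benzyl derivative (2-O-benzyl ether on ring A, benzyl ester on ring B). One hydrogenolysis frees both groups.
2. Key disconnection (new step): the ring A C6–CH2 bond. It is made last, on the intact depside, by ester-directed C–H acylmethylation with a hexanoyl sulfoxonium ylide. No activated keto acid, which would close to an isocoumarin, is ever needed.
3. The 2'-OMe group comes from 2'-OH by methylation after the ester is made. The ring A acyl group doubles as the protecting group of the 4'-OH.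
4. The depside C(=O)–O bond comes from O-benzyl-4-methoxysalicylic acid and benzyl olivetolate, by acylation at the non-chelated 4-OH.
5. No ring is formed. Ring A is bought as 4-methoxysalicylic acid and ring B as olivetolic acid.

Assumption: the target SMILES holds no stereocentre, stereogenic axis or stereogenic double bond. The compound is achiral, there is no enantiomer to select, and no step creates a stereocentre.

**Route**

Step 1
Reactants: 1 2-hydroxy-4-methoxybenzoic acid
Product: 2 benzyl 2-(benzyloxy)-4-methoxybenzoate
Conditions: BnBr (2.4 equiv), K2CO3 (3 equiv), DMF, 60 °C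
Reagents that add atoms: benzyl bromide, BrCc1ccccc1
Why: Williamson etherification and carboxylate O-alkylation (SN2) with excess benzyl bromide alkylate both acidic OH groups, and nothing else in 1 can react.

Step 2
Reactants: 2 benzyl 2-(benzyloxy)-4-methoxybenzoate
Product: 3 O-benzyl-4-methoxysalicylic acid [2-(benzyloxy)-4-methoxybenzoic acid]
Conditions: NaOH (3 equiv), THF/MeOH/H2O, 60 °C; then dilute aq HCl
Reagents that add atoms: sodium hydroxide, [Na+].[OH-]
Why: Saponification (acyl–oxygen cleavage) of the mono-ortho-substituted benzyl ester is easy, while the aryl benzyl and aryl methyl ethers are inert to hydroxide.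

Step 3
Reactants: 4 olivetolic acid (2,4-dihydroxy-6-pentylbenzoic acid)
Product: 5 benzyl 2,4-dihydroxy-6-pentylbenzoate (benzyl olivetolate)
Conditions: BnBr (1.05 equiv), KHCO3 (1.2 equiv), DMF, rt
Reagents that add atoms: benzyl bromide, BrCc1ccccc1
Why: This is a chemoselective carboxylate SN2 alkylation, because KHCO3 ionises only the carboxylic acid and room temperature avoids decarboxylation of the resorcylic acid.

Step 4
Reactants: 3 O-benzyl-4-methoxysalicylic acid; 5 benzyl 2,4-dihydroxy-6-pentylbenzoate
Product: 6 benzyl 4-{[2-(benzyloxy)-4-methoxybenzoyl]oxy}-2-hydroxy-6-pentylbenzoate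
Conditions: dicyclohexylcarbodiimide (1.1 equiv), DMAP (0.1 equiv), CH2Cl2, 0 °C to rt
Reagents that add atoms: none
Why: In this Steglich esterification the free 4-OH of 5 is acylated, while the 2-OH is hydrogen-bonded to the ester carbonyl and sterically shielded, which is the usual selectivity of para-depside couplings.

Step 5
Reactants: 6 benzyl 4-{[2-(benzyloxy)-4-methoxybenzoyl]oxy}-2-hydroxy-6-pentylbenzoate
Product: 7 benzyl 4-{[2-(benzyloxy)-4-methoxybenzoyl]oxy}-2-methoxy-6-pentylbenzoate
Conditions: MeI (5 equiv), anhydrous K2CO3 (2 equiv), acetone, reflux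
Reagents that add atoms: iodomethane, CI
Why: In this Williamson etherification the only remaining OH is deprotonated and methylated by SN2, and the aryl benzoate, benzyl ester and benzyl ether survive anhydrous carbonate in acetone.

Step 6
Reactants: 8 trimethylsulfoxonium iodide; 9 hexanoyl chloride
Product: 11 dimethylsulfoxonium 2-oxoheptylide, via dimethylsulfoxonium methylide 10 (not isolated)
Conditions: 8 (3 equiv), KOtBu (3 equiv), THF, reflux 2 h; then 9 (1 equiv), 0 °C to rt
Reagents that add atoms: none
Why: C-acylation of the Corey–Chaykovsky ylide by the acid chloride is followed by deprotonation by a second equivalent of ylide, which gives the bench-stable carbonyl-stabilised sulfoxonium ylide.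

Step 7
Reactants: 7 benzyl 4-{[2-(benzyloxy)-4-methoxybenzoyl]oxy}-2-methoxy-6-pentylbenzoate; 11 dimethylsulfoxonium 2-oxoheptylide
Product: 12 benzyl 4-{[2-(benzyloxy)-4-methoxy-6-(2-oxoheptyl)benzoyl]oxy}-2-methoxy-6-pentylbenzoate
Conditions: [Cp*IrCl2]2 (4 mol %), AgNTf2 (16 mol %), PivOH (30 mol %), Li2CO3 (15 mol %), DCE/HFIP 4:1, 50 °C, 11 (1.5 equiv) added by syringe pump over 8 h
Reagents that add atoms: none
Why: Proposed new method: aryl-ester-directed ortho C–H acylmethylation of a depside; the cationic Cp*Ir fragment (trivalent iridium) binds the depside carbonyl oxygen, and pivalate-assisted concerted metalation–deprotonation gives a five-membered iridacycle at C6, the only free ortho position of ring A (the two ring B C–H bonds next to the acyloxy group are each flanked by two substituents and would need a six-membered metallacycle, and the ring B ester has no ortho C–H); ylide 11 then binds through carbon and loses DMSO to give an iridium carbene, 1,1-migratory insertion forms the aryl–CH bond, and protodemetalation by PivOH releases ketone 12, whose now twisted 2,6-disubstituted ester lets go of the metal; HFIP hydrogen-bonds the liberated DMSO so that it does not displace the weak ester donor, slow addition suppresses carbene dimerisation, and the base-free, mildly acidic medium at 50 °C disfavours enolate attack on the aryl ester (isocoumarin formation); the closest known reaction types are Cp*Rh- and Cp*Ir-catalysed C–H acylmethylation with sulfoxonium ylides under nitrogen or carboxylate directing groups and Cp*Ir-catalysed ortho C–H amidation of alkyl benzoates, whereas carbene transfer directed by a neutral aryl ester has not been shown.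

Step 8
Reactants: 12 benzyl 4-{[2-(benzyloxy)-4-methoxy-6-(2-oxoheptyl)benzoyl]oxy}-2-methoxy-6-pentylbenzoate
Product: 13 confluentic acid
Conditions: H2 (1 atm), 10% Pd/C, EtOAc, rt
Reagents that add atoms: none
Why: Catalytic hydrogenolysis cleaves the benzyl ether and the benzyl ester under neutral conditions and leaves the dialkyl-type ketone, the depside ester and the methyl ethers untouched.

**Compound list**
1 | 2-hydroxy-4-methoxybenzoic acid (4-methoxysalicylic acid), achiral | COc1ccc(C(=O)O)c(O)c1 | starting material
2 | benzyl 2-(benzyloxy)-4-methoxybenzoate, achiral | COc1ccc(C(=O)OCc2ccccc2)c(OCc2ccccc2)c1 | intermediate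
3 | 2-(benzyloxy)-4-methoxybenzoic acid, achiral | COc1ccc(C(=O)O)c(OCc2ccccc2)c1 | intermediate
4 | olivetolic acid (2,4-dihydroxy-6-pentylbenzoic acid), achiral | CCCCCc1cc(O)cc(O)c1C(=O)O | starting material
5 | benzyl 2,4-dihydroxy-6-pentylbenzoate, achiral | CCCCCc1cc(O)cc(O)c1C(=O)OCc1ccccc1 | intermediate
6 | benzyl 4-{[2-(benzyloxy)-4-methoxybenzoyl]oxy}-2-hydroxy-6-pentylbenzoate, achiral | CCCCCc1cc(OC(=O)c2ccc(OC)cc2OCc2ccccc2)cc(O)c1C(=O)OCc1ccccc1 | intermediate
7 | benzyl 4-{[2-(benzyloxy)-4-methoxybenzoyl]oxy}-2-methoxy-6-pentylbenzoate, achiral | CCCCCc1cc(OC(=O)c2ccc(OC)cc2OCc2ccccc2)cc(OC)c1C(=O)OCc1ccccc1 | intermediate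
8 | trimethylsulfoxonium iodide | C[S+](C)(C)=O.[I-] | starting material
9 | hexanoyl chloride | CCCCCC(=O)Cl | starting material
10 | dimethylsulfoxonium methylide (formed in the flask, not isolated) | [CH2-][S+](C)(C)=O | intermediate
11 | dimethylsulfoxonium 2-oxoheptylide (1-[dimethyl(oxo)-λ6-sulfanylidene]heptan-2-one) | CCCCCC(=O)[CH-][S+](C)(C)=O | intermediate
12 | benzyl 4-{[2-(benzyloxy)-4-methoxy-6-(2-oxoheptyl)benzoyl]oxy}-2-methoxy-6-pentylbenzoate, achiral | CCCCCC(=O)Cc1cc(OC)cc(OCc2ccccc2)c1C(=O)Oc1cc(CCCCC)c(C(=O)OCc2ccccc2)c(OC)c1 | intermediate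
13 | confluentic acid (4-{[2-hydroxy-4-methoxy-6-(2-oxoheptyl)benzoyl]oxy}-2-methoxy-6-pentylbenzoic acid), achiral | CCCCCC(=O)Cc1cc(OC)cc(O)c1C(=O)Oc1cc(CCCCC)c(C(=O)O)c(OC)c1 | target

**Totals**
Total step count: 8.
Longest linear sequence: 6 steps (steps 1, 2, 4, 5, 7 and 8).

**Three steps most likely to fail**

Step 7 (the proposed new step).
- Risks: the neutral ester is a weak donor, so turnover may be low against DMSO and the ylide carbonyl. The metal enolate may also attack the aryl ester and expel ring B as an isocoumarin forms.
- Fallback: it uses known chemistry only, sets out from 3, 11 and 7, and comes back at 12.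
- Acid 3 and ylide 11 are joined by the known carboxylate-directed C–H activation and annulation of benzoic acids with acyl sulfoxonium ylides ([RuCl2(p-cymene)]2, AgSbF6, NaOAc, DCE, 100 °C). This gives 8-(benzyloxy)-6-methoxy-3-pentyl-1H-isochromen-1-one F1.
- KOH in aqueous EtOH at reflux, then cold acidification, opens the enol lactone to 2-(benzyloxy)-4-methoxy-6-(2-oxoheptyl)benzoic acid F2.
- In parallel the stock of 7 is methanolysed (K2CO3, MeOH, rt; the 2,6-disubstituted benzyl ester of ring B is inert) to benzyl 4-hydroxy-2-methoxy-6-pentylbenzoate F3.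
- Dicyclohexylcarbodiimide in toluene, without any base so that re-closure to F1 is limited, couples F2 and F3 in the classical depside manner to give 12.

Step 5.
- Risks: the chelated, hindered 2'-OH may methylate slowly. Prolonged carbonate treatment may cleave or transacylate the depside ester.
- Fallback: it sets out from 6 and comes back at 7.
- Phenoxide alkylation is replaced by a Mitsunobu etherification (MeOH, PPh3, DIAD, THF, 0 °C to rt). Methanol is activated as the alkoxyphosphonium electrophile under neutral conditions, so no free phenoxide or carbonate ever meets the aryl ester.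
- This makes no new compound (F0).

Step 4.
- Risks: some acylation at the 2-OH, bis-acylation, or N-acylurea formation would erode the yield of the convergent step.
- Fallback: it sets out from 5 (with 3) and comes back at 7. The two hydroxyl groups are told apart before the coupling, so 6 and step 5 are bypassed.
- MOMCl and i-Pr2NEt in CH2Cl2 at 0 °C etherify the non-chelated 4-OH of 5 to give benzyl 2-hydroxy-4-(methoxymethoxy)-6-pentylbenzoate F4. Any regioisomer is removed at this cheap stage.
- MeI and K2CO3 in DMF give benzyl 2-methoxy-4-(methoxymethoxy)-6-pentylbenzoate F5.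
- HCl in MeOH at rt removes the acetal to give benzyl 4-hydroxy-2-methoxy-6-pentylbenzoate F3, which has a single hydroxyl group.
- Esterification of F3 with 3 (dicyclohexylcarbodiimide, DMAP, CH2Cl2) gives 7 directly.

**Further compounds**
F1 | step 7 | 8-(benzyloxy)-6-methoxy-3-pentyl-1H-isochromen-1-one | CCCCCC1=Cc2cc(OC)cc(OCc3ccccc3)c2C(=O)O1
F2 | step 7 | 2-(benzyloxy)-4-methoxy-6-(2-oxoheptyl)benzoic acid | CCCCCC(=O)Cc1cc(OC)cc(OCc2ccccc2)c1C(=O)O
F3 | step 7 | benzyl 4-hydroxy-2-methoxy-6-pentylbenzoate | CCCCCc1cc(O)cc(OC)c1C(=O)OCc1ccccc1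
F0 | step 5 | none | none
F4 | step 4 | benzyl 2-hydroxy-4-(methoxymethoxy)-6-pentylbenzoate | CCCCCc1cc(OCOC)cc(O)c1C(=O)OCc1ccccc1
F5 | step 4 | benzyl 2-methoxy-4-(methoxymethoxy)-6-pentylbenzoate | CCCCCc1cc(OCOC)cc(OC)c1C(=O)OCc1ccccc1
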